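In a one-step world, each substrate falls by its own pseudo-first-order law under the same catalyst and partner. The ratio of the logarithms of what remains is then a constant, the selectivity factor s, and it carries a flask from one conversion to the other.

all flasks: left-handed substrate 14 mM; right-handed substrate 14 mM

| flask | coupling partner | free catalyst | remark | time |
|---|---|---|---|---|
| winter | 1.1 equiv (fed, over 6.0 min) | 1.7 mol% | run made earlier; the fed solution adds 0.20 times the starting volume |  |
| dawn | 1.1 equiv (fed, over 6.0 min) | 7.7 mol% | run made earlier; the fed solution adds 0.20 times the starting volume |  |
| violet | 1.10 equiv | 1.5 mol% | everything together at the start, the whole solution of coupling partner included, so that from the start the volume is larger by 0.20 times the starting volume | 3.0 h |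
| amber | 1.10 equiv (fed, over 6.0 min) | 5 mol% | the fed solution adds 0.20 times the starting volume | 1.5 h |

| run | time / min | left-handed product / % | right-handed product / % |
|---|---|---|---|
| winter | 4.00 | 0 | 0.1 |
| winter | 6.00 | 0.9 | 0 |
| winter | 8.00 | 0.5 | 0 |
| winter | 12.0 | 1.1 | 0 |
| winter | 20.0 | 1.3 | 0 |
| winter | 30.0 | 3.4 | 0.5 |
| winter | 50.0 | 4.1 | 0.8 |
| dawn | 4.00 | 0.7 | 0.3 |
| dawn | 6.00 | 1.5 | 0.6 |
| dawn | 8.00 | 2.0 | 0 |
| dawn | 12.0 | 4.5 | 1.0 |
| dawn | 20.0 | 8.0 | 1.3 |
| dawn | 30.0 | 10.8 | 2.6 |
| dawn | 50.0 | 15.1 | 3.4 |

(scatter of a reading: 0.3 percentage points)

* the winner by share of left-handed product in all that became left-handed product or right-handed product; "neither" if no more than 2 percentage points parts them (violet / amber / neither)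
* share of left-handed product in all that became left-handed product or right-handed product, violet
* share of left-handed product in all that became left-handed product or right-handed product, amber

- free catalyst is single-handed; left-handed substrate and right-handed substrate are mirror images of each other, charged as a racemate, each of them at the stated concentration
- charges are per starting volume, the dose included; the dosed solution carries all of it

The last dawn reading has converted 30.2% of the left-handed substrate and 6.80% of the right-handed, so s = 5.11, a reading in which right-handed product at 3.4% carries a scatter of 0.3 percentage points. Dawn's logarithm of left-handed substrate is 4.20 times winter's for 4.53 times the catalyst, so you take the order in catalyst as one and scale that logarithm by loading times time: 1.17 for amber and 0.701 for violet.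

The bound from above is the share at zero conversion, s/(1+s) = 83.6%, since the left-handed substrate depletes faster. For the bound from below, note that dawn's logarithmic rate falls from 0.523 h⁻¹ up to 20.0 min to 0.349 h⁻¹ late on. Scaling therefore overstates conversion over these longer times. It gives left-handed conversions of 34.3% for amber and 22.3% for violet. Through s, the shares are at least 81.3% for amber and 82.2% for violet, 0.90 points apart.

The forecast says neither, with violet at 82% (79% to 85%) and amber at 81% (78% to 84%): “The gap is under 2 points.” Its violet value lies just under your lower bound of 82.2%, and its amber value lies just under your lower bound of 81.3%.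

The flask gives neither: violet 83.5%, about level with your upper bound of 83.6%, and amber 82.8%, above its lower bound, the two 0.70 points apart against a margin of 2 points.

    free catalyst + left-handed substrate ⇌ catalyst intermediate A (K = 120 M⁻¹, k = 2.60 M⁻¹ s⁻¹)
    free catalyst + right-handed substrate ⇌ catalyst intermediate B (K = 37.0 M⁻¹, k = 3.40 M⁻¹ s⁻¹)
    coupling partner + catalyst intermediate A → free catalyst + left-handed product (k = 0.410 M⁻¹ s⁻¹)
    coupling partner + catalyst intermediate B → free catalyst + right-handed product (k = 0.200 M⁻¹ s⁻¹)
    free catalyst ⇌ dormant form (K = 1.70, k = 4.20 × 10⁻⁴ s⁻¹)

The neighbour is amber with 2.80 equiv of coupling partner, read at the same 1.5 h. Its unbound left-handed substrate stands at 37% of charge, so s puts the right-handed substrate at 82.4% of charge and the share at 78.2%. That flask shows right-handed substrate at 81% of charge and a share of 76.7%.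

(The data come from a simulation with constants of no real substance; noise was put on by code.)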